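Its constants are assumed; what happens was integrated by code.

I began with amounts: each target holds one substrate and one partner, and each of those has taken up one reagent.

    substrate + reagent → open intermediate (k1 = 5.7 M⁻¹ min⁻¹)
    reagent + partner → second intermediate (k2 = 0.19 M⁻¹ min⁻¹)
    open intermediate + second intermediate → target (k3 = 0.10 M⁻¹ min⁻¹)
    2 second intermediate → homo product (k4 = 0.039 M⁻¹ min⁻¹)
    gas ⇌ reagent, rate k5*(csat - [reagent]) (k5 = 0.12 min⁻¹, csat = 45 mM)

| setting | Monday's | Sunday's | Wednesday's |
|---|---|---|---|
| substrate | 0.50 M | 0.50 M | 0.50 M |
| partner | 0.300 M | 0.600 M | 1.20 M |
| gas | 45 mM (held) | 45 mM (held) | 45 mM (held) |
| time | 15 h | 15 h | 15 h |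

1. amount of target at the end, in percent of the substrate charged for Monday's, Sunday's, Wednesday's, in this order
2. how that number moves from the first to the last of them (hardly changes / rises all the way / falls, then rises / rises, then falls / falls all the way)

- a step written with two of one species runs at k times the square of its concentration and takes two of it each time
- at the start none of reagent is dissolved
- "hardly changes" means that all values lie within two and a half points (for a concentration: within two and a half percent of the largest)
- run time (Monday's): 15 h

**Partner cover.** My bench rule was the limiting reagent. Monday's flask held 60.0 % of partner per substrate, and this cover, partner charged over substrate charged, caps the target in percent of substrate charged whenever it is below 100 %. Sunday's cover was 120 % and Wednesday's 240 %, so both flasks charged more partner than substrate and the rule capped them at 100 %.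

**Time check.** Full transfer delivers 0.324 M h⁻¹ of reagent. Wednesday's flask needed one reagent per substrate and per partner, which is 5.25 h at that rate, less than the 15 h allowed.

**The border.** The rule treats partner as if none were lost, yet two second intermediates can pair to homo product. Second intermediate goes to target at 0.10 M⁻¹ min⁻¹ times open intermediate times second intermediate, and to homo product at 0.0780 M⁻¹ min⁻¹ times its own square. The two rates are equal when second intermediate stands at 1.28 times the open intermediate, and there the rule stops working. Sunday's flask had 0.100 M of partner to spare over the substrate, so I allowed it some loss. I committed to just under 60.0 % for Monday's flask, somewhat under 100 % for Sunday's, and about 100 % for Wednesday's.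

**The forecast.** The forecast gave 56 %, 96 % and 99.5 %, a number that rises all the way. For the larger charges it reasoned that “the partner is in excess, so the homo-coupling loss is covered”.

**The flasks.** The simulation gave 57.4 %, 95.6 % and 100 %, a number that rises all the way, as forecast. In Monday's flask the main reason for the missing target was the falling level of partner: with that fall taken away, the target reached >99.9 % instead of 57.4 %. Taking away the homo step was not the reason, since it gave 59.8 %, about the cover of 60.0 %. Sunday's flask, with a cover of 120 %, ended with 4.38 % of the substrate charged still standing as open intermediate.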